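## Structural features

The target 30 (C42H30O23) is a linear chain of seven benzene rings, A to G, joined by six diaryl ether oxygens and carrying seventeen free phenolic hydroxyls. It has no stereocentre, so no neighbouring stereocentres need to be controlled. Ring A is a 2,4,6-trihydroxyphenyl end group and rings B, D and F are 3,5-dihydroxy-1,4-phenylenedioxy units. Ring C carries five oxygens (two adjacent aryloxy groups, three adjacent hydroxyls), ring E two adjacent aryloxy groups and two hydroxyls, and ring G is a 3,4,5-trihydroxyphenyl end group. Each ether oxygen links a carbon flanked by two oxygen-bearing carbons on one ring to a carbon with at least one ortho hydrogen on the next ring. The real difficulty is therefore six hindered ether bonds between electron-rich rings, with the correct regiochemistry on rings C and E. The free polyphenol oxidises readily in air, especially in base. Any 4-aryloxy-2,6-dioxygenated phenol on the way is a hydroquinone monoether that an oxidant converts to a quinone with loss of the aryloxy group. The key step exploits ring G: C1 bears the ether oxygen to ring F, C4 (para) a hydroxyl, C3 and C5 oxygens, and C2 and C6 hydrogens. This maps onto a carbene carbon (C1), an alkyne (C2, C3), a carbonyl ligand (C4) and a vinyl group (C5, C6).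

## Logic of the disconnections

30 from 29. The sixteen oxygen–alkyl bonds (fourteen O–CH3, two O–CH2CH3) are cut. The polyphenol cannot be carried through coupling or organometallic steps, whereas the alkyl ethers are neutral, chromatographable and tolerant of oxidants. The demand is one reagent that cleaves methyl and ethyl aryl ethers, spares six diaryl ether bonds, and allows isolation without base or air.

29 from 27 and 28. Three C–C bonds of ring G are cut: C1–C2, C3–C4 and C4–C5, with C4 traced to a carbonyl ligand of chromium. Ring G has the 4-aryloxyphenol pattern, so the hindered oxygen–C1 bond need not be made by substitution at an aromatic carbon. Ring G shrinks to a two-carbon alkyne, one CO and a three-carbon vinylcarbene. The forward step needs the C–H carbon of 28 to bond to the carbene carbon, CO insertion to beat five-membered ring closure, and a non-oxidising work-up.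

27 from 25 and 20. The bond between the ring F oxygen and the carbene carbon is cut. A carbene carbon bearing an acyloxy group behaves as an acylating agent, so this hindered ether bond forms by addition–elimination at a non-aromatic sp2 carbon. The cut separates the all-organic hexamer 20 from the small organometallic 25. The hindered phenol must attack the carbene carbon faster than the acyl carbon and faster than the activated complex decays; 20 is therefore the limiting component.

25 from 21 and 22. The bond between the carbene carbon and the vinyl carbon is cut, a carbonyl ligand of 22 being the electrophile. Both pieces are catalogue reagents. The vinyllithium from 21 must keep its Z geometry and must not eliminate ethoxide.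

20 from 18, and 18 from 17 and 2. The ring F hydroxyl is traced through formate 19 to a formyl group, and then the bond between the ring E oxygen and C4 of ring F is cut. The formyl group para to bromine activates the coupling and afterwards becomes the hindered hydroxyl, so the nucleophile for the next stage appears exactly where it is needed. The demands are aryl migration in the peracid oxidation and exclusion of oxidant once the phenol is free.

17 from 15, and 15 from 13 and 14. The ring E hydroxyl is traced through 16 to a formyl group, and the bond between the ring D oxygen and C2 of ring E is cut. In 14 the bromine is ortho to the formyl group, which fixes the 1,2-relation of the two ether oxygens and the 3,5-dimethoxy pattern of ring E in one catalogue compound. The coupling must tolerate an ortho substituent on the electrophile.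

13 from 11, and 11 from 10 and 2. Ring D is removed like ring F: the hydroxyl is traced through 12 to a formyl group and the bond between the ring C oxygen and C4 of ring D is cut. The nucleophile 10 is flanked by an aryloxy and a methoxy group, so it is paired with the unhindered electrophile 2.

10 from 8, 8 from 5 and 7, and 7 from 6. The ring C hydroxyl is traced through 9 to a formyl group, the bond between the ring B oxygen and C2 of ring C is cut, and the formyl C–C bond of 7 is cut. The two free positions of 6 are equivalent, so formylation can give only one isomer and ring C's five-oxygen pattern is secured by symmetry. The coupling must work on a bromide with a methoxy group para to it.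

5 from 3, and 3 from 1 and 2. The ring B hydroxyl is traced through 4 to a formyl group and the bond between the ring A oxygen and C4 of ring B is cut. This leaves two catalogue compounds. The forward coupling joins a 2,6-disubstituted phenoxide to a bromide with two ortho hydrogens.

## Other disconnections considered

Alternative 1: Twelve aryl C–O(H) bonds are traced to twelve aryl C–CHO bonds. In the forward sense the dodeca-aldehyde heptamer A1 would be oxidised by mCPBA to twelve aryl formates and methanolysed to the dodecaphenol A2.
- In favour: the groups that become hydroxyls first act as two ortho acceptors at each hindered carbon, so every hindered ether bond could be made by uncatalysed fluoride displacement, and fragments could be joined convergently.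
- Against: twelve oxidations on one molecule must all take the aryl-migration course and must all go to completion. Each phenol freed by premature formate loss would meet remaining peracid. The polyformyl phenoxides are weak nucleophiles and base-sensitive. A2 still carries five methyl ethers, which must be removed from a free dodecaphenol.
- Comparison: on structure it treats all six ether bonds by one logic, whereas the chosen plan places a single formyl group at a time on the unhindered side. On mechanism both of its reaction types are fully established, and in this respect it is better founded than the chosen benzannulation. On step economy it is equal or slightly better, because it can be convergent. Its weakness is that the risk is concentrated in a twelve-fold late transformation; the chosen plan forms one ring while every other oxygen is masked.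

Alternative 2: Two C–C bonds of ring C are cut, one between the two ether-bearing carbons and one between the C–H carbon and the carbon that becomes the free hydroxyl. In the forward sense the cyclobutenone A3 (rings D to G on its aryloxy group) would be heated with the aryl ethynyl ether A4 (rings A and B). Ring opening to a vinylketene, [2+2] addition to A4, a second four-electron opening and a six-electron closure would give the phenol A5.
- In favour: the most crowded ring is assembled with both of its hindered ether oxygens already attached to non-aromatic carbons. The union is convergent (two rings plus four rings), needs no metal, and its regiochemistry follows from the polarity of the alkynyl ether.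
- Against: A3 needs three differentiated oxygen substituents on a four-membered ring. A4 is the ethynyl ether of a 2,6-disubstituted phenol. The four-ring and two-ring aryloxy groups still require four ether couplings of the kind used in the chosen plan.
- Comparison: on structure it solves the two hardest ether bonds at once, whereas the chosen key step solves one. On mechanism the cascade belongs to a reaction class already practised with alkynyl ethers, so it is better precedented than the chosen key step. On step economy the total count would probably be higher, but the longest linear sequence would be shorter, and on convergence it is the better plan.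

Alternative 3: The two C–C bonds of ring D between each hydroxyl carbon and its neighbouring C–H carbon (ester-bearing at that stage) are cut. In the forward sense the sodium enolate of the 3-aryloxyglutaconate A6 (rings A to C) would be acylated twice on carbon by the aryloxymalonyl dichloride A7 (rings E to G), and enolisation would give the dihydroxy diester A8.
- In favour: the chain is divided in the middle into three rings, one ring and three rings, the highest convergence of all the plans. Both ether oxygens of ring D are attached before the ring exists.
- Against: acylation on oxygen leading to pyranones competes with acylation on carbon. A7 has an acidic hydrogen and can form a ketene. The second acylation must occur at the less acidic terminus. The two ester groups must later be hydrolysed and lost as CO2, and both three-ring halves still need four ether couplings.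
- Comparison: on structure its convergence is better than that of the chosen linear plan. On mechanism it uses classical carbonyl condensations, but their chemoselectivity on these substrates is the least predictable of the three alternatives. On step economy it is about equal in total (the ester removal adds steps) and better in longest linear sequence.

Key step: step 14

Assumption: 1, 2, 14 and 28 (the last as its solution in hexanes) are taken as catalogue compounds; 7 is made in step 3 because its supply is less certain.

Remark: a ring-by-ring check of 27 and 29 against 30 shows the same oxygen pattern (fourteen methyl ethers, two ethyl ethers, one free hydroxyl), so no structure needs correction. The Z geometry of 27 is kept because the stable cis-vinyllithium delivers it and aromatisation erases it.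

## Steps

Step 1
Reactants: 1 2,4,6-trimethoxyphenol; 2 4-bromo-2,6-dimethoxybenzaldehyde
Product: 3 2,6-dimethoxy-4-(2,4,6-trimethoxyphenoxy)benzaldehyde (rings A–B aldehyde)
Conditions: CuI (10 mol%), picolinic acid (20 mol%), K3PO4, DMSO, 90 °C, Ar
Reagents that add atoms: none
Why: Copper-catalysed Ullmann diaryl ether coupling; the bromide is activated by the para formyl group and has two ortho hydrogens, so the 2,6-disubstituted phenoxide meets little steric resistance, and picolinic acid is a ligand suited to hindered phenols.

Step 2
Reactants: 3 rings A–B aldehyde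
Product: 5 2,6-dimethoxy-4-(2,4,6-trimethoxyphenoxy)phenol (rings A–B phenol), via rings A–B aryl formate 4 (not isolated)
Conditions: mCPBA, CH2Cl2, 0 °C to rt; aq Na2S2O3 wash; then K2CO3 (cat.), MeOH, Ar, 0 °C
Reagents that add atoms: mCPBA, O=C(OO)c1cccc(Cl)c1
Why: Dakin-type sequence: Baeyer–Villiger oxidation of an aldehyde with two ortho alkoxy groups and a para aryloxy group proceeds with aryl migration to the formate, which is then methanolysed. Peracid is destroyed before base is added, because the free phenol is a hydroquinone monoether.

Step 3
Reactants: 6 5-bromo-1,2,3-trimethoxybenzene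
Product: 7 6-bromo-2,3,4-trimethoxybenzaldehyde
Conditions: POCl3, DMF, 0 to 90 °C; then H2O
Reagents that add atoms: N,N-dimethylformamide, CN(C)C=O; water, O
Why: Vilsmeier–Haack formylation; the two free positions of 6 are equivalent by symmetry and each is para to one methoxy group and ortho to another, so a single aldehyde should form.

Step 4
Reactants: 5 rings A–B phenol; 7 6-bromo-2,3,4-trimethoxybenzaldehyde
Product: 8 6-[2,6-dimethoxy-4-(2,4,6-trimethoxyphenoxy)phenoxy]-2,3,4-trimethoxybenzaldehyde (rings A–C aldehyde)
Conditions: CuI (10 mol%), picolinic acid (20 mol%), K3PO4, DMSO, 100 °C, Ar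
Reagents that add atoms: none
Why: Ullmann coupling at a bromide ortho to a formyl group, which assists the copper insertion; the methoxy group para to bromine is the central one of three and is twisted out of conjugation, so its deactivating effect should be small.

Step 5
Reactants: 8 rings A–C aldehyde
Product: 10 6-[2,6-dimethoxy-4-(2,4,6-trimethoxyphenoxy)phenoxy]-2,3,4-trimethoxyphenol (rings A–C phenol), via rings A–C aryl formate 9 (not isolated)
Conditions: mCPBA, CH2Cl2, 0 °C to rt; aq Na2S2O3 wash; then K2CO3 (cat.), MeOH, Ar, 0 °C
Reagents that add atoms: mCPBA, O=C(OO)c1cccc(Cl)c1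
Why: Baeyer–Villiger oxidation with aryl migration (ortho aryloxy, ortho and para methoxy groups make the ring the migrating group), then formate methanolysis; the product is a guaiacol-type phenol and is less oxidation-prone than 5.

Step 6
Reactants: 10 rings A–C phenol; 2 4-bromo-2,6-dimethoxybenzaldehyde
Product: 11 rings A–D aldehyde, the 4-formyl-3,5-dimethoxyphenyl ether of 10
Conditions: CuI (10 mol%), picolinic acid (20 mol%), K3PO4, DMSO, 90 °C, Ar
Reagents that add atoms: none
Why: Ullmann coupling as in step 1; the more crowded phenoxide of 10 (flanked by an aryloxy and a methoxy group) is matched with the electrophile that has two ortho hydrogens.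

Step 7
Reactants: 11 rings A–D aldehyde
Product: 13 rings A–D phenol, the 4-hydroxy-3,5-dimethoxyphenyl ether of 10, via rings A–D aryl formate 12 (not isolated)
Conditions: mCPBA, CH2Cl2, 0 °C to rt; aq Na2S2O3 wash; then K2CO3 (cat.), MeOH, Ar, 0 °C
Reagents that add atoms: mCPBA, O=C(OO)c1cccc(Cl)c1
Why: Baeyer–Villiger oxidation and methanolysis as in step 2; the formate masks the hydroquinone monoether until all peracid has been removed.

Step 8
Reactants: 13 rings A–D phenol; 14 2-bromo-4,6-dimethoxybenzaldehyde
Product: 15 rings A–E aldehyde, the 2-formyl-3,5-dimethoxyphenyl ether of 13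
Conditions: CuI (10 mol%), picolinic acid (20 mol%), K3PO4, DMSO, 100 °C, Ar
Reagents that add atoms: none
Why: Ullmann coupling at a bromide ortho to the formyl group, both methoxy groups being meta to bromine; the position of the bromine in 14 sets the 1,2-relation of the two ether oxygens of ring E.

Step 9
Reactants: 15 rings A–E aldehyde
Product: 17 rings A–E phenol, the 2-hydroxy-3,5-dimethoxyphenyl ether of 13, via rings A–E aryl formate 16 (not isolated)
Conditions: mCPBA, CH2Cl2, 0 °C to rt; aq Na2S2O3 wash; then K2CO3 (cat.), MeOH, Ar, 0 °C
Reagents that add atoms: mCPBA, O=C(OO)c1cccc(Cl)c1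
Why: Baeyer–Villiger oxidation with aryl migration (ortho aryloxy, ortho and para methoxy groups), then formate methanolysis, as in step 5.

Step 10
Reactants: 17 rings A–E phenol; 2 4-bromo-2,6-dimethoxybenzaldehyde
Product: 18 rings A–F aldehyde, the 4-formyl-3,5-dimethoxyphenyl ether of 17
Conditions: CuI (10 mol%), picolinic acid (20 mol%), K3PO4, DMSO, 90 °C, Ar
Reagents that add atoms: none
Why: Ullmann coupling as in step 6, again pairing a crowded phenoxide with the unhindered, formyl-activated bromide.

Step 11
Reactants: 18 rings A–F aldehyde
Product: 20 rings A–F phenol, the 4-hydroxy-3,5-dimethoxyphenyl ether of 17 (fourteen methyl ethers), via rings A–F aryl formate 19 (not isolated)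
Conditions: mCPBA, CH2Cl2, 0 °C to rt; aq Na2S2O3 wash; then K2CO3 (cat.), MeOH, Ar, 0 °C
Reagents that add atoms: mCPBA, O=C(OO)c1cccc(Cl)c1
Why: Baeyer–Villiger oxidation and methanolysis as in step 2; the oxidation-sensitive phenol 20 is released only after the oxidant has been removed and is kept under argon.

Step 12
Reactants: 21 (Z)-1-bromo-2-ethoxyethene; 22 hexacarbonylchromium Cr(CO)6
Product: 25 tetramethylammonium pentacarbonyl[(Z)-3-ethoxy-1-oxidoprop-2-en-1-ylidene]chromate, via (Z)-2-ethoxyvinyllithium 23 (not isolated), via lithium acylate 24 (not isolated)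
Conditions: n-BuLi, THF, −78 °C; Cr(CO)6, −78 to 0 °C; then Me4NBr, H2O, 0 °C
Reagents that add atoms: tetramethylammonium bromide, C[N+](C)(C)C.[Br-]
Why: Bromine–lithium exchange with retention of the Z geometry (the cis arrangement of lithium and ethoxy resists β-elimination at −78 °C), addition of the vinyllithium to a carbonyl ligand of Cr(CO)6 to give the acylate, and cation metathesis to the storable tetramethylammonium salt.

Step 13
Reactants: 25 tetramethylammonium acylate; 20 rings A–F phenol
Product: 27 pentacarbonyl[(rings A–F aryloxy)((Z)-2-ethoxyvinyl)carbene]chromium, the aryloxy group being that of 20, via acetoxycarbene complex 26 (not isolated)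
Conditions: AcBr, CH2Cl2, −40 °C (25 in threefold excess); then 20, −40 to 0 °C; rapid filtration through silica under Ar
Reagents that add atoms: none
Why: O-Acylation of the acylate gives an acyloxycarbene whose carbene carbon behaves like a mixed anhydride; the phenol adds there and acetate leaves (addition–elimination, the established entry to alkoxy- and aryloxycarbene complexes that cannot be made by O-alkylation). The excess of 25 makes the hexamer 20 the limiting component.

Step 14
Reactants: 27 aryloxy(2-ethoxyvinyl)carbene complex; 28 ethoxyacetylene
Product: 29 rings A–G heptamer with ring G as 3,5-diethoxy-4-hydroxyphenyl, the 3,5-diethoxy-4-hydroxyphenyl ether of 20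
Conditions: 28 (2–3 equiv, slow addition), THF, 45 °C, sealed vessel, Ar; then air, rt
Reagents that add atoms: none
Why: Proposed new method: the closest known reaction type is the Dötz benzannulation of alkoxy- or aryloxy(alkenyl)carbene complexes of zerovalent chromium with alkynes, which has not been shown for a 2-alkoxyvinyl carbene combined with an alkynyl ether on an oligomeric aryloxy group. Loss of one CO (the cis ethoxy oxygen can occupy the vacant site reversibly) lets 28 bind; its nucleophilic C–H carbon bonds to the electrophilic carbene carbon and its ethoxy-bearing carbon becomes the new chromium-bound carbon, so the steric rule (larger alkyne substituent next to the CO-derived carbon) and the polarity of the alkynyl ether point the same way. CO insertion then gives a chromium-bound dienylketene, ring G closes by thermal disrotatory six-electron electrocyclisation between the ketene carbon and the ethoxy-bearing vinyl terminus, and the cyclohexadienone tautomerises to the phenol; the three new bonds are C1–C2, C3–C4 and C4–C5 of ring G. No stereocentre is formed, and the Z geometry of the vinyl ether is erased on aromatisation. The selectivity needed is CO insertion in preference to five-membered ring closure or repeated alkyne insertion: the aryloxy group is a weaker donor than an alkoxy group and keeps chromium electron-poor, THF is the solvent class in which phenol formation is favoured for chromium, and slow addition keeps the concentration of 28 low. The hindered ether bond of ring F already exists in 27, so the step places no steric demand on that oxygen. Chromium should be released by brief exposure to air; stronger oxidants are excluded because 29 is a hydroquinone monoether.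

Step 15
Reactants: 29 rings A–G heptamer
Product: 30 CNP0351377.0, the rings A–G heptamer with seventeen free hydroxyls
Conditions: BBr3 (large excess), CH2Cl2, −78 °C to rt, Ar; then H2O, 0 °C; EtOAc extraction, Sephadex LH-20 under Ar
Reagents that add atoms: none
Why: Lewis acid ether cleavage: each alkyl aryl ether oxygen binds boron and bromide attacks the methyl or ethyl carbon by SN2, while the diaryl ether bonds offer no sp3 carbon and persist. Acidic, oxygen-free work-up protects the pyrogallol and phloroglucinol units.

## Compound list

1 | 2,4,6-trimethoxyphenol | COc1cc(OC)c(O)c(OC)c1 | starting material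
2 | 4-bromo-2,6-dimethoxybenzaldehyde | COc1cc(Br)cc(OC)c1C=O | starting material
3 | 2,6-dimethoxy-4-(2,4,6-trimethoxyphenoxy)benzaldehyde (rings A–B aldehyde) | O=Cc1c(OC)cc(Oc2c(OC)cc(OC)cc2OC)cc1OC | intermediate
4 | 2,6-dimethoxy-4-(2,4,6-trimethoxyphenoxy)phenyl formate (rings A–B aryl formate, formed in the flask) | O=COc1c(OC)cc(Oc2c(OC)cc(OC)cc2OC)cc1OC | intermediate
5 | 2,6-dimethoxy-4-(2,4,6-trimethoxyphenoxy)phenol (rings A–B phenol) | Oc1c(OC)cc(Oc2c(OC)cc(OC)cc2OC)cc1OC | intermediate
6 | 5-bromo-1,2,3-trimethoxybenzene | COc1cc(Br)cc(OC)c1OC | starting material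
7 | 6-bromo-2,3,4-trimethoxybenzaldehyde | COc1cc(Br)c(C=O)c(OC)c1OC | intermediate
8 | 6-[2,6-dimethoxy-4-(2,4,6-trimethoxyphenoxy)phenoxy]-2,3,4-trimethoxybenzaldehyde (rings A–C aldehyde) | O=Cc1c(Oc2c(OC)cc(Oc3c(OC)cc(OC)cc3OC)cc2OC)cc(OC)c(OC)c1OC | intermediate
9 | rings A–C aryl formate, the formate ester of 10 (formed in the flask) | O=COc1c(Oc2c(OC)cc(Oc3c(OC)cc(OC)cc3OC)cc2OC)cc(OC)c(OC)c1OC | intermediate
10 | 6-[2,6-dimethoxy-4-(2,4,6-trimethoxyphenoxy)phenoxy]-2,3,4-trimethoxyphenol (rings A–C phenol) | Oc1c(Oc2c(OC)cc(Oc3c(OC)cc(OC)cc3OC)cc2OC)cc(OC)c(OC)c1OC | intermediate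
11 | rings A–D aldehyde, the 4-formyl-3,5-dimethoxyphenyl ether of 10 | O=Cc1c(OC)cc(Oc2c(Oc3c(OC)cc(Oc4c(OC)cc(OC)cc4OC)cc3OC)cc(OC)c(OC)c2OC)cc1OC | intermediate
12 | rings A–D aryl formate, the formate ester of 13 (formed in the flask) | O=COc1c(OC)cc(Oc2c(Oc3c(OC)cc(Oc4c(OC)cc(OC)cc4OC)cc3OC)cc(OC)c(OC)c2OC)cc1OC | intermediate
13 | rings A–D phenol, the 4-hydroxy-3,5-dimethoxyphenyl ether of 10 | Oc1c(OC)cc(Oc2c(Oc3c(OC)cc(Oc4c(OC)cc(OC)cc4OC)cc3OC)cc(OC)c(OC)c2OC)cc1OC | intermediate
14 | 2-bromo-4,6-dimethoxybenzaldehyde | COc1cc(Br)c(C=O)c(OC)c1 | starting material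
15 | rings A–E aldehyde, the 2-formyl-3,5-dimethoxyphenyl ether of 13 | O=Cc1c(Oc2c(OC)cc(Oc3c(Oc4c(OC)cc(Oc5c(OC)cc(OC)cc5OC)cc4OC)cc(OC)c(OC)c3OC)cc2OC)cc(OC)cc1OC | intermediate
16 | rings A–E aryl formate, the formate ester of 17 (formed in the flask) | O=COc1c(Oc2c(OC)cc(Oc3c(Oc4c(OC)cc(Oc5c(OC)cc(OC)cc5OC)cc4OC)cc(OC)c(OC)c3OC)cc2OC)cc(OC)cc1OC | intermediate
17 | rings A–E phenol, the 2-hydroxy-3,5-dimethoxyphenyl ether of 13 | Oc1c(Oc2c(OC)cc(Oc3c(Oc4c(OC)cc(Oc5c(OC)cc(OC)cc5OC)cc4OC)cc(OC)c(OC)c3OC)cc2OC)cc(OC)cc1OC | intermediate
18 | rings A–F aldehyde, the 4-formyl-3,5-dimethoxyphenyl ether of 17 | O=Cc1c(OC)cc(Oc2c(Oc3c(OC)cc(Oc4c(Oc5c(OC)cc(Oc6c(OC)cc(OC)cc6OC)cc5OC)cc(OC)c(OC)c4OC)cc3OC)cc(OC)cc2OC)cc1OC | intermediate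
19 | rings A–F aryl formate, the formate ester of 20 (formed in the flask) | O=COc1c(OC)cc(Oc2c(Oc3c(OC)cc(Oc4c(Oc5c(OC)cc(Oc6c(OC)cc(OC)cc6OC)cc5OC)cc(OC)c(OC)c4OC)cc3OC)cc(OC)cc2OC)cc1OC | intermediate
20 | rings A–F phenol, the 4-hydroxy-3,5-dimethoxyphenyl ether of 17 | Oc1c(OC)cc(Oc2c(Oc3c(OC)cc(Oc4c(Oc5c(OC)cc(Oc6c(OC)cc(OC)cc6OC)cc5OC)cc(OC)c(OC)c4OC)cc3OC)cc(OC)cc2OC)cc1OC | intermediate
21 | (Z)-1-bromo-2-ethoxyethene | CCO/C=C\Br | starting material
22 | hexacarbonylchromium Cr(CO)6 | O=C=[Cr](=C=O)(=C=O)(=C=O)(=C=O)=C=O | starting material
23 | (Z)-2-ethoxyvinyllithium (formed in the flask) | CCO/C=C\[Li] | intermediate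
24 | lithium pentacarbonyl[(Z)-3-ethoxy-1-oxidoprop-2-en-1-ylidene]chromate (formed in the flask) | [Li+].CCO/C=C\C([O-])=[Cr](=C=O)(=C=O)(=C=O)(=C=O)=C=O | intermediate
25 | tetramethylammonium pentacarbonyl[(Z)-3-ethoxy-1-oxidoprop-2-en-1-ylidene]chromate | C[N+](C)(C)C.CCO/C=C\C([O-])=[Cr](=C=O)(=C=O)(=C=O)(=C=O)=C=O | intermediate
26 | pentacarbonyl[acetoxy((Z)-2-ethoxyvinyl)carbene]chromium (formed in the flask) | CCO/C=C\C(OC(C)=O)=[Cr](=C=O)(=C=O)(=C=O)(=C=O)=C=O | intermediate
27 | pentacarbonyl[(rings A–F aryloxy)((Z)-2-ethoxyvinyl)carbene]chromium | CCO/C=C\C(Oc1c(OC)cc(Oc2c(Oc3c(OC)cc(Oc4c(Oc5c(OC)cc(Oc6c(OC)cc(OC)cc6OC)cc5OC)cc(OC)c(OC)c4OC)cc3OC)cc(OC)cc2OC)cc1OC)=[Cr](=C=O)(=C=O)(=C=O)(=C=O)=C=O | intermediate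
28 | ethoxyacetylene | CCOC#C | starting material
29 | rings A–G heptamer with ring G as 3,5-diethoxy-4-hydroxyphenyl and fourteen methyl ethers | CCOc1cc(Oc2c(OC)cc(Oc3c(Oc4c(OC)cc(Oc5c(Oc6c(OC)cc(Oc7c(OC)cc(OC)cc7OC)cc6OC)cc(OC)c(OC)c5OC)cc4OC)cc(OC)cc3OC)cc2OC)cc(OCC)c1O | intermediate
30 | CNP0351377.0, rings A–G heptamer with seventeen free hydroxyls | Oc1cc(O)c(Oc2cc(O)c(Oc3cc(O)c(O)c(O)c3Oc3cc(O)c(Oc4cc(O)cc(O)c4Oc4cc(O)c(Oc5cc(O)c(O)c(O)c5)c(O)c4)c(O)c3)c(O)c2)c(O)c1 | target

## Step count and least certain steps

Total: 15 steps. Longest linear sequence: 13 steps (steps 1, 2, 4 to 11, 13, 14 and 15, from 1 to 30). Step 3 and step 12 are one-step side branches.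

Step 14 (key step). The most likely failure is that the alkyne-inserted intermediate closes a five-membered ring without taking up CO, or that the alkynyl ether inserts repeatedly and oligomerises at chromium. Both partners are strongly donor-substituted and the inserted carbene is itself ethoxy-stabilised, which makes these paths plausible. Hydrolysis of the aryloxycarbene by adventitious water is a further loss channel, from which 20 would be recoverable. The fallback uses known chemistry, sets out from 20 and returns at 30. Phenol 20 is coupled with 2 under the copper conditions of step 10 to give the rings A–G aldehyde F1. Peracid oxidation as in step 11 passes through the rings A–G aryl formate F2 and, after methanolysis, gives the heptamer phenol with ring G as 4-hydroxy-3,5-dimethoxyphenyl F3, the dimethyl analogue of 29. BBr3 under the conditions of step 15 then cleaves its sixteen methyl ethers and delivers 30.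

Step 13. The most likely failure is acyl transfer: the hindered phenol attacks the acetyl carbonyl and not the carbene carbon. The acyloxycarbene may also decay above about −20 °C before the slow addition is complete, or the ethoxy group at the vinylogous position may be displaced. A first adjustment within the same approach would be a pivaloyl group in place of acetyl. The fallback sets out from 20 and returns at 30 without chromium. Copper-catalysed coupling of 20 with the unactivated bromide 6 (conditions of step 1 at 110 °C) would give the heptamer heptadecamethyl ether F4, with ring G as 3,4,5-trimethoxyphenyl. BBr3 under the conditions of step 15 cleaves its seventeen methyl ethers to 30. The route described under step 14 is equally open at this point.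

Step 4. The most likely failure is slow substitution at a bromide that is para to a methoxy group and faces a bulky phenoxide, so that debromination of 7 or oxidative loss of the phenoxide of 5 overtakes coupling. The fallback sets out from 5 and returns at 8. 5-Fluoro-1,2,3-trimethoxybenzene F5 is formylated as in step 3 to 6-fluoro-2,3,4-trimethoxybenzaldehyde F6. Phenol 5 then displaces the fluoride without copper (K2CO3, DMF, 120 °C), a nucleophilic aromatic substitution activated by the ortho formyl group, giving 8.

Step 15. The most likely failure is incomplete cleavage of the sixteen ethers, because partially dealkylated boron chelates precipitate, together with air oxidation of the pyrogallol units during isolation of a very polar product. The fallback sets out from 29 and returns at 30. The crude product of the BBr3 treatment is not purified but peracetylated (Ac2O, pyridine) to the heptadecaacetate of 30 F7. F7 is purified on silica and then deacetylated by HCl (cat.) in MeOH under Ar to 30.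

## Further compounds

F1 | step 14 | rings A–G aldehyde, the 4-formyl-3,5-dimethoxyphenyl ether of 20 | O=Cc1c(OC)cc(Oc2c(OC)cc(Oc3c(Oc4c(OC)cc(Oc5c(Oc6c(OC)cc(Oc7c(OC)cc(OC)cc7OC)cc6OC)cc(OC)c(OC)c5OC)cc4OC)cc(OC)cc3OC)cc2OC)cc1OC
F2 | step 14 | rings A–G aryl formate, the formate ester of F3 | O=COc1c(OC)cc(Oc2c(OC)cc(Oc3c(Oc4c(OC)cc(Oc5c(Oc6c(OC)cc(Oc7c(OC)cc(OC)cc7OC)cc6OC)cc(OC)c(OC)c5OC)cc4OC)cc(OC)cc3OC)cc2OC)cc1OC
F3 | step 14 | heptamer phenol with ring G as 4-hydroxy-3,5-dimethoxyphenyl (sixteen methyl ethers) | Oc1c(OC)cc(Oc2c(OC)cc(Oc3c(Oc4c(OC)cc(Oc5c(Oc6c(OC)cc(Oc7c(OC)cc(OC)cc7OC)cc6OC)cc(OC)c(OC)c5OC)cc4OC)cc(OC)cc3OC)cc2OC)cc1OC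
F4 | step 13 | heptamer heptadecamethyl ether, the 3,4,5-trimethoxyphenyl ether of 20 | COc1cc(Oc2c(OC)cc(Oc3c(Oc4c(OC)cc(Oc5c(Oc6c(OC)cc(Oc7c(OC)cc(OC)cc7OC)cc6OC)cc(OC)c(OC)c5OC)cc4OC)cc(OC)cc3OC)cc2OC)cc(OC)c1OC
F5 | step 4 | 5-fluoro-1,2,3-trimethoxybenzene | COc1cc(F)cc(OC)c1OC
F6 | step 4 | 6-fluoro-2,3,4-trimethoxybenzaldehyde | COc1cc(F)c(C=O)c(OC)c1OC
F7 | step 15 | heptadecaacetate of 30 | CC(=O)Oc1cc(OC(C)=O)c(Oc2cc(OC(C)=O)c(Oc3cc(OC(C)=O)c(OC(C)=O)c(OC(C)=O)c3Oc3cc(OC(C)=O)c(Oc4cc(OC(C)=O)cc(OC(C)=O)c4Oc4cc(OC(C)=O)c(Oc5cc(OC(C)=O)c(OC(C)=O)c(OC(C)=O)c5)c(OC(C)=O)c4)c(OC(C)=O)c3)c(OC(C)=O)c2)c(OC(C)=O)c1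
A1 | alternative 1 | heptamer dodeca-aldehyde with five methyl ethers | COc1cc(C=O)c(Oc2cc(C=O)c(Oc3cc(C=O)c(OC)c(C=O)c3Oc3cc(C=O)c(Oc4cc(C=O)cc(C=O)c4Oc4cc(C=O)c(Oc5cc(OC)c(OC)c(OC)c5)c(C=O)c4)c(C=O)c3)c(C=O)c2)c(C=O)c1
A2 | alternative 1 | heptamer dodecaphenol with five methyl ethers | COc1cc(O)c(Oc2cc(O)c(Oc3cc(O)c(OC)c(O)c3Oc3cc(O)c(Oc4cc(O)cc(O)c4Oc4cc(O)c(Oc5cc(OC)c(OC)c(OC)c5)c(O)c4)c(O)c3)c(O)c2)c(O)c1
A3 | alternative 2 | 2-(rings D–G aryloxy)-3,4-dimethoxycyclobut-2-en-1-one (racemic at C4) | COC1C(=O)C(Oc2cc(OC)c(Oc3cc(OC)cc(OC)c3Oc3cc(OC)c(Oc4cc(OC)c(OC)c(OC)c4)c(OC)c3)c(OC)c2)=C1OC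
A4 | alternative 2 | rings A–B aryl ethynyl ether, 2-ethynyloxy-1,3-dimethoxy-5-(2,4,6-trimethoxyphenoxy)benzene | C#COc1c(OC)cc(Oc2c(OC)cc(OC)cc2OC)cc1OC
A5 | alternative 2 | heptamer with one free ring C hydroxyl and sixteen methyl ethers | Oc1cc(Oc2c(OC)cc(Oc3c(OC)cc(OC)cc3OC)cc2OC)c(Oc2cc(OC)c(Oc3cc(OC)cc(OC)c3Oc3cc(OC)c(Oc4cc(OC)c(OC)c(OC)c4)c(OC)c3)c(OC)c2)c(OC)c1OC
A6 | alternative 3 | dimethyl (E)-3-(rings A–C aryloxy)pent-2-enedioate | COC(=O)/C=C(/Oc1c(Oc2c(OC)cc(Oc3c(OC)cc(OC)cc3OC)cc2OC)cc(OC)c(OC)c1OC)CC(=O)OC
A7 | alternative 3 | 2-(rings E–G aryloxy)malonyl dichloride | O=C(Cl)C(Oc1cc(OC)cc(OC)c1Oc1cc(OC)c(Oc2cc(OC)c(OC)c(OC)c2)c(OC)c1)C(Cl)=O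
A8 | alternative 3 | heptamer with ring D as a dihydroxy diester and fifteen methyl ethers | COC(=O)c1c(O)c(Oc2cc(OC)cc(OC)c2Oc2cc(OC)c(Oc3cc(OC)c(OC)c(OC)c3)c(OC)c2)c(O)c(C(=O)OC)c1Oc1c(Oc2c(OC)cc(Oc3c(OC)cc(OC)cc3OC)cc2OC)cc(OC)c(OC)c1OC
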